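**Retrosynthetic overview**
1. The strategy rests on the 2-monosubstituted furan. Its ring carbons C2–C5 (C24–C27 of the C27 chain, counted from the carboxyl carbon) and its ring oxygen are read as a terminal (E)-buta-1,3-dienyl unit plus one oxygen atom of O2.
2. The furan, the only ring of the target, is made in the penultimate step from diene ester 10: singlet-oxygen [4+2] addition gives a transient 3,6-dihydro-1,2-dioxine ring, which base and then acid convert to the furan in the same flask. Saponification then gives the acid.
3. Ester 10 is cut at the C6–C7 sp–sp bond (Cadiot–Chodkiewicz) into methyl 6-bromohex-5-ynoate 9 and dienyne 7.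
4. Dienyne 7 comes from hexadecanolide 1 by half-reduction, (E)-selective allylphosphonate olefination (C24=C25), Appel bromination and acetylide displacement (C8–C9).
5. Ring order: the dioxine ring (transient) and then the furan ring, both in step 7.

Key step: step 7

Remark: the target has no stereocentre. The only stereochemical element to control is the (E) geometry of C24=C25 in 10, which is consumed in the key step. Positions are numbered along the C27 chain of 10 throughout.

**Step 1**
Reactants: 1 hexadecanolide (oxacycloheptadecan-2-one)
Product: 2 16-hydroxyhexadecanal
Conditions: i-Bu2AlH (1.1 equiv), CH2Cl2, −78 °C; MeOH quench, aq. KNaC4H4O6 (potassium sodium tartrate)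
Reagents that add atoms: none
Why: Partial hydride reduction of a lactone, in which the aluminium hemiacetal is stable at −78 °C and releases the aldehyde only on work-up, so the open-chain hydroxyaldehyde of the 17-membered lactone should be obtained without over-reduction.

**Step 2**
Reactants: 2 16-hydroxyhexadecanal; 3 diethyl allylphosphonate
Product: 4 (16E)-nonadeca-16,18-dien-1-ol
Conditions: 3 (2.5 equiv), n-BuLi (2.4 equiv), THF, −78 °C; HMPA; then 2, −78 °C → rt
Reagents that add atoms: none
Why: Horner–Wadsworth–Emmons-type olefination in which the lithiated allylic phosphonate adds through its α-carbon to the aldehyde and HMPA promotes loss of lithium diethyl phosphate from the β-oxido phosphonate, which should give the new double bond predominantly (E), the first equivalent of anion being consumed by the free hydroxyl.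

**Step 3**
Reactants: 4 (16E)-nonadeca-16,18-dien-1-ol
Product: 5 (3E)-19-bromononadeca-1,3-diene
Conditions: CBr4, PPh3, CH2Cl2, 0 °C
Reagents that add atoms: tetrabromomethane BrC(Br)(Br)Br
Why: Appel reaction, an SN2 displacement of the alkoxyphosphonium ion by bromide at the primary carbon under neutral conditions that leave the conjugated diene untouched.

**Step 4**
Reactants: 5 (3E)-19-bromononadeca-1,3-diene; 6 lithium acetylide ethylenediamine complex
Product: 7 (3E)-henicosa-1,3-dien-20-yne
Conditions: LiC≡CH·H2NCH2CH2NH2 (2.5 equiv), DMSO, 10 °C → rt
Reagents that add atoms: none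
Why: SN2 alkylation of an acetylide by a primary bromide in a dipolar aprotic solvent, with the acetylide too weak a base to deprotonate the allylic position of the diene.

**Step 5**
Reactants: 8 methyl hex-5-ynoate
Product: 9 methyl 6-bromohex-5-ynoate
Conditions: NBS (1.1 equiv), AgNO3 (10 mol %), acetone, rt, dark
Reagents that add atoms: N-bromosuccinimide O=C1CCC(=O)N1Br
Why: Silver-catalysed electrophilic bromination of a terminal alkyne through its silver acetylide, which is selective for the sp C–H bond and tolerates the ester.

**Step 6**
Reactants: 7 (3E)-henicosa-1,3-dien-20-yne; 9 methyl 6-bromohex-5-ynoate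
Product: 10 methyl (24E)-heptacosa-24,26-dien-5,7-diynoate
Conditions: CuCl (5 mol %), NH2OH·HCl, 30% aq. n-BuNH2, THF, 0 °C, slow addition of 9 (1.2 equiv)
Reagents that add atoms: none
Why: Cadiot–Chodkiewicz coupling, in which the copper acetylide of 7 displaces bromine from 9 to form the C6–C7 sp–sp bond, hydroxylamine keeping copper in the monovalent state so that oxidative homocoupling is suppressed and the low temperature and short contact time sparing the methyl ester.

**Step 7**
Reactants: 10 methyl (24E)-heptacosa-24,26-dien-5,7-diynoate
Product: 14 methyl 23-(furan-2-yl)tricosa-5,7-diynoate, via endoperoxide 11 (not isolated), via cis-hydroxyenal 12 (not isolated), via lactol 13 (not isolated)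
Conditions: O2, 5,10,15,20-tetraphenylporphyrin (TPP, cat.), CH2Cl2, visible light (>400 nm), 0 °C; then Ar purge, dark, Et3N (0.3 equiv), rt; then p-TsOH·H2O (0.5 equiv), 0 °C → rt
Reagents that add atoms: dioxygen O=O
Why: Sensitised singlet oxygen adds suprafacially to C24 and C27 of the s-cis conformer of the terminal (E)-diene in a concerted [4+2] cycloaddition, the standard endoperoxide formation of 1,3-dienes, which closes the six-membered 3,6-dihydro-1,2-dioxine ring of 11 and forms the C24–O and C27–O bonds. Triethylamine then removes a proton from the ring CH2–O carbon (C27) with cleavage of the O–O bond (Kornblum–DeLaMare rearrangement) to give cis-hydroxyenal 12, whose C24 hydroxyl adds to the C27 aldehyde in a 5-exo-trig closure to lactol 13, and acid-catalysed loss of water aromatises 13 to the furan, so that the ring O–C24 bond stems from the cycloaddition and the ring O–C27 bond from the lactol closure (deprotonation at C24 instead would lead through the cis-hydroxyenone to the same furan). The only stereocentre formed, C24 in 11 to 13, arises as a racemate and is erased on aromatisation, so no stereocontrol is required. The step needs the [4+2] mode to outrun the ene reaction at the allylic C23 hydrogens, which the (E) geometry secures by letting the diene reach the s-cis conformer without strain while the 1,2-disubstituted C24=C25 bond is a poor ene partner. It also needs chemoselectivity for the diene, which the substrate provides because the conjugated diyne, the ester and the saturated chain do not react with singlet oxygen under visible-light sensitisation. The furan, itself a fast acceptor of singlet oxygen, is protected because it is generated only after the lamp is off and the oxygen has been purged.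

**Step 8**
Reactants: 14 methyl 23-(furan-2-yl)tricosa-5,7-diynoate
Product: 15 23-(furan-2-yl)tricosa-5,7-diynoic acid
Conditions: LiOH·H2O (3 equiv), THF/MeOH/H2O, rt; 1 M HCl to pH 4, 0 °C
Reagents that add atoms: lithium hydroxide [Li+].[OH-]
Why: Saponification by acyl–oxygen cleavage under conditions to which the furan and the diyne are stable, with cold and only mildly acidic work-up to protect the acid-sensitive furan.

**Compound list**
1 | hexadecanolide (oxacycloheptadecan-2-one) | O=C1CCCCCCCCCCCCCCCO1 | starting material
2 | 16-hydroxyhexadecanal | O=CCCCCCCCCCCCCCCCO | intermediate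
3 | diethyl allylphosphonate | C=CCP(=O)(OCC)OCC | starting material
4 | (16E)-nonadeca-16,18-dien-1-ol | OCCCCCCCCCCCCCCC/C=C/C=C | intermediate
5 | (3E)-19-bromononadeca-1,3-diene | BrCCCCCCCCCCCCCCC/C=C/C=C | intermediate
6 | lithium acetylide ethylenediamine complex | [Li]C#C.NCCN | starting material
7 | (3E)-henicosa-1,3-dien-20-yne | C#CCCCCCCCCCCCCCCC/C=C/C=C | intermediate
8 | methyl hex-5-ynoate | C#CCCCC(=O)OC | starting material
9 | methyl 6-bromohex-5-ynoate | COC(=O)CCCC#CBr | intermediate
10 | methyl (24E)-heptacosa-24,26-dien-5,7-diynoate | COC(=O)CCCC#CC#CCCCCCCCCCCCCCCC/C=C/C=C | intermediate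
11 | methyl 23-(3,6-dihydro-1,2-dioxin-3-yl)tricosa-5,7-diynoate (racemic) | COC(=O)CCCC#CC#CCCCCCCCCCCCCCCCC1C=CCOO1 | intermediate
12 | methyl (25Z)-24-hydroxy-27-oxoheptacos-25-ene-5,7-diynoate (racemic) | COC(=O)CCCC#CC#CCCCCCCCCCCCCCCCC(O)/C=C\C=O | intermediate
13 | methyl 23-(5-hydroxy-2,5-dihydrofuran-2-yl)tricosa-5,7-diynoate (diastereomer mixture) | COC(=O)CCCC#CC#CCCCCCCCCCCCCCCCC1C=CC(O)O1 | intermediate
14 | methyl 23-(furan-2-yl)tricosa-5,7-diynoate | COC(=O)CCCC#CC#CCCCCCCCCCCCCCCCc1ccco1 | intermediate
15 | 23-(furan-2-yl)tricosa-5,7-diynoic acid | O=C(O)CCCC#CC#CCCCCCCCCCCCCCCCc1ccco1 | target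

**Step count**
Total steps: 8. Longest linear sequence: 7 (steps 1–4 and 6–8, from hexadecanolide 1).

**Steps most likely to fail**

1. Step 7. The cycloaddition of a monosubstituted acyclic diene may be slow, so that the ene reaction at C23 and bleaching of the sensitiser gain ground, and the acid stage may degrade the nascent furan. The fallback brings the furan in preformed and sets out from 2. Seyferth–Gilbert homologation of 2 with dimethyl (1-diazo-2-oxopropyl)phosphonate and K2CO3 in MeOH should give heptadec-16-yn-1-ol F1. Appel bromination (CBr4, PPh3, CH2Cl2) should give 17-bromoheptadec-1-yne F2. Alkylation of 2-lithiofuran (3 equiv, from furan and n-BuLi, THF, 0 °C → rt) should give 2-(heptadec-16-yn-1-yl)furan F3; the first equivalent only converts the alkyne into its lithium acetylide, which does not alkylate in THF without a dipolar cosolvent. Cadiot–Chodkiewicz coupling of F3 with 9 under the conditions of step 6 returns to the route at 14.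

2. Step 2. The lithium alkoxide of 2 may slow the addition, and γ-attack of the allylic anion or incomplete (E)-selectivity may erode the diene quality on which step 7 depends. The fallback sets out from 2 and fixes the geometry in two Wittig reactions. Ph3P=CHCHO in toluene at 80 °C should give (2E)-18-hydroxyoctadec-2-enal F4. Methylenation with Ph3P=CH2 (from Ph3PCH3Br and KOt-Bu, 2.5 equiv, THF, 0 °C) returns to the route at 4 with the (E) double bond carried over unchanged.

3. Step 6. Homocoupling of either alkyne may compete with the cross-coupling, and the primary amine may slowly convert the methyl ester into an amide. The fallback couples at the carboxylic acid stage and sets out from 9. Saponification (LiOH, THF/H2O, then dilute HCl) should give 6-bromohex-5-ynoic acid F5. Its carboxylate is coupled with 7 (CuCl, NH2OH·HCl, aq. n-BuNH2, THF, 0 °C) to give (24E)-heptacosa-24,26-dien-5,7-diynoic acid F6, which acid–base extraction frees from the neutral homodimer of 7. Methylation (MeI, K2CO3, DMF, rt) returns to the route at 10.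

**Further compounds**
F1 | step 7 | heptadec-16-yn-1-ol | C#CCCCCCCCCCCCCCCCO
F2 | step 7 | 17-bromoheptadec-1-yne | C#CCCCCCCCCCCCCCCCBr
F3 | step 7 | 2-(heptadec-16-yn-1-yl)furan | C#CCCCCCCCCCCCCCCCc1ccco1
F4 | step 2 | (2E)-18-hydroxyoctadec-2-enal | OCCCCCCCCCCCCCCC/C=C/C=O
F5 | step 6 | 6-bromohex-5-ynoic acid | OC(=O)CCCC#CBr
F6 | step 6 | (24E)-heptacosa-24,26-dien-5,7-diynoic acid | OC(=O)CCCC#CC#CCCCCCCCCCCCCCCC/C=C/C=C
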